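## Analysis of the target

The target (C25H38O2) is a cembrane-like 14-membered carbocycle, C1 to C14, with a 6-methylhepta-1,5-dien-2-yl side chain whose methylene C15=C16 sits directly on C1. The ring is numbered from the stereocentre C1 through C2, the C3=C4 alkene (methyl on C4), the C7=C8 alkene (carboxyl on C8) and the C11=C12 alkene (methyl on C12) to C14. C3=C4 is Z (C2 and C5 cis), C7=C8 is E by the priority rules (C6 trans to the carboxyl, hence cis to C9), and C11=C12 is E. C1 is the only stereocentre and is R; it lies between two methylene groups and a 1,1-disubstituted alkene, so no neighbouring heteroatom can direct its formation. The molecule is a skipped pentaene: acid can trigger cation–olefin reactions, move the C15=C16 methylene to C1=C15 (which would erase the stereocentre), or isomerise the Z alkene. The difficulty is to close a 14-membered ring, fix three trisubstituted ring alkenes and set one remote stereocentre. The strategy rests on reading C2 as the allylic terminus of a neryl-type unit (C2–C3=C4) and the array C1–C15(=C16) as what an allylsilane C1=C15–C16–Si leaves behind after attacking an electrophile through C1.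

## Retrosynthetic reasoning

**26 to 25.** The acid 26 is traced to its methyl ester 25. The ester is more than a protecting group: it makes C7=C8 electron-poor, which is needed in the ring-closing step. The forward reaction is a plain saponification.

**25 to 24 (C1–C2).** The ring is opened between C1 and C2. This is the one ring bond whose formation can also create the stereocentre and the exocyclic methylene, and cutting it leaves a linear polyprenoid, 24, with every alkene already in place. In 24, C2 carries chloride (Z allylic chloride) and C1=C15 is an allylsilane with silicon on C16. The forward step has to ionise the C2–Cl bond, let only the allylsilane capture the cation through C1, and do so on one face.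

**24 to 23 to 22.** The labile allylic chloride is made last from alcohol 23, which is released from silyl ether 22. The silyl ether carries the C2 oxygen through the fragment union.

**22 to 21 to 20 + 7 (C9–C10).** C9–C10 is a bis-allylic bond and C9 is the methylene of an α-substituted acrylate. The acetate 7 serves as the electrophile and the sulfone-stabilised allyl anion of 20 as the nucleophile. The addition–elimination forms C9–C10 and sets the C7=C8 geometry together. The sulfone in 21 is then removed reductively. The cut divides the chain into a C10 and a C15 piece, each from a terpene alcohol.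

**7 to 6 to 4 + 5, and 4 to 1.** The C7–C8 bond comes from a Morita–Baylis–Hillman reaction of aldehyde 4 with methyl acrylate 5, which supplies C8, C9 and the carboxyl carbon. Aldehyde 4 is nerol 1 after silylation (2), epoxidation of the remote alkene (3) and cleavage. Nerol delivers the Z C3=C4 alkene ready-made.

**20 to 16 to 12 + 15, and 12 to 8.** The C1=C15 alkene is made by Horner–Wadsworth–Emmons olefination of aldehyde 12 with phosphonate 15, which is assembled from 13 and 14. The ester carbon of 16 becomes C16 and is converted through alcohol 17 and chloride 18 into the silylmethyl group of 20. Aldehyde 12 is geraniol 8 after conversion to bromide 9 and sulfone 10, epoxidation (11) and cleavage. Geraniol delivers the E C11=C12 alkene.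

## Alternatives that were turned down

**Alternative 1:** Ireland–Claisen route through a macrolactone, cutting C13–C14.
- Disconnection and key step: the precursor is the 14-membered lactone A2, with the ring oxygen on C11, the isopropenyl group C12=C13 on C11 and the acyl carbon on C14. Enolisation and O-silylation of A2, then the [3,3] shift, would form C13–C14, break O–C11 and give carbocycle A1 with the E C11=C12 alkene and a carboxyl on C14.
- For: the ring is first closed by lactonisation, the most dependable entry to a 14-membered ring. The C–C bond then forms in a concerted step that does not depend on dilution. C1 would be set earlier by well-tested auxiliary or catalyst control. On certainty of ring formation and of absolute configuration this plan is stronger than the chosen one.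
- Against: A1 has a carboxyl on C14 that the target lacks. Its radical removal creates a C14 radical next to the C1 vinyl group, where a 1,2-vinyl shift through a cyclopropylcarbinyl radical can move the side chain and destroy C1. The C8 carboxyl must be carried as a silyl ether and oxidised afterwards (deprotection and two oxidations). The E/Z outcome at C11=C12 depends on chair versus boat in a transannularly constrained transition state. C1 needs its own enantioselective sequence in a chain with no nearby functional group.
- Comparison: at least five steps follow ring formation, against one in the chosen route. The chosen route offers ring, stereocentre and methylene in one step from two terpene alcohols, at the price of an unproven enantioselective step.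

**Alternative 2:** Electroreductive decarboxylative alkenylation, cutting C4–C5.
- Disconnection and key step: the precursor is the linear compound A4, with a Z alkenyl iodide at C4 and an N-acyloxyphthalimide whose carbonyl is on C5. At a cathode with NiBr2(dme) and 2,2′-bipyridine, loss of CO2 would give the C5 radical; capture by the alkenylnickel species and reductive elimination form C4–C5 with retention and give macrocycle A3.
- For: the Z geometry of C3=C4 is brought in with the iodide and is not at risk, and C1 is set beforehand. On geometric integrity of C3=C4 and on stereochemical certainty this plan is stronger than the chosen one, which relies on a non-rotating allyl cation and on a chiral ion pair.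
- Against: at high dilution the radical and the nickel centre must meet within one molecule. Premature reduction of the radical and protodehalogenation then compete, and the coupling is established between separate partners, not for 14-membered carbocycles. A conjugated ester is reducible and a radical acceptor, so C8 must be a silyloxymethyl group and be oxidised in three later steps. A stereodefined Z trisubstituted alkenyl iodide and a separate asymmetric construction of C1 lengthen the route.
- Comparison: the chosen route is shorter and builds the ring and C1 together; Alternative 2 separates the two risks but pays in steps.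

**Alternative 3:** Asymmetric chromium allylation macrocyclisation, cutting C1–C14, then deoxygenation.
- Disconnection and key step: the precursor is the linear compound A6, with an aldehyde at C14 and an allylic bromide at C16. Divalent chromium (CrCl2) with a chiral ligand would give an allylchromium species that adds through C1 to the aldehyde in a chair transition state, giving the anti homoallylic alcohol A5 with the C15=C16 methylene.
- For: chromium-mediated aldehyde allylation is among the best-tested macrocyclisations, tolerates the ester and gives γ-attack with anti selectivity. On precedent for the ring-closing event it is stronger than the chosen plan, and it also forms C1 and the methylene in the ring-closing step.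
- Against: A5 carries a hydroxyl on C14 that must be removed in two further steps, through a C14 radical that is homoallylic to C15=C16 (again the 1,2-vinyl shift risk). A6 is a β,γ-unsaturated aldehyde, prone to enolise and to move C11=C12 into conjugation. Ligand control at chromium is established mainly for intermolecular cases.
- Comparison: the chosen route reaches the same C1/methylene array with the polarity reversed (electrophile at C2 instead of C14). It needs no sacrificial oxygen and no sensitive aldehyde, and has one step after ring closure instead of three.

Key step: step 19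

Remark: the atom numbers C1–C16 of the target are kept for all linear intermediates.
Remark: the stereocentres in 3, 6, 7, 11, 15 and 21 are erased later; these compounds are carried as racemates.
Remark: the sense of induction of the thiourea in step 19 cannot be predicted; the enantiomer found to give R at C1 is the one used.

## Route

Step 1
Reactants: 1 nerol, (2Z)-3,7-dimethylocta-2,6-dien-1-ol
Product: 2 tert-butyl{[(2Z)-3,7-dimethylocta-2,6-dien-1-yl]oxy}dimethylsilane
Conditions: TBSCl, imidazole, DMF, 0 °C to rt
Reagents that add atoms: tert-butyldimethylsilyl chloride, CC(C)(C)[Si](C)(C)Cl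
Why: Silylation of a primary allylic alcohol under basic conditions; nothing here can isomerise the Z alkene.

Step 2
Reactants: 2 tert-butyl{[(2Z)-3,7-dimethylocta-2,6-dien-1-yl]oxy}dimethylsilane
Product: 3 tert-butyl{[(2Z)-5-(3,3-dimethyloxiran-2-yl)-3-methylpent-2-en-1-yl]oxy}dimethylsilane (racemic)
Conditions: mCPBA (1.0 equiv), NaHCO3, CH2Cl2, −20 to 0 °C
Reagents that add atoms: 3-chloroperbenzoic acid, OOC(=O)c1cccc(Cl)c1
Why: Prilezhaev epoxidation with limiting peracid; the remote trisubstituted alkene is more electron-rich than the one next to the allylic oxygen, which is inductively deactivated.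

Step 3
Reactants: 3 tert-butyl{[(2Z)-5-(3,3-dimethyloxiran-2-yl)-3-methylpent-2-en-1-yl]oxy}dimethylsilane
Product: 4 (4Z)-6-[(tert-butyldimethylsilyl)oxy]-4-methylhex-4-enal
Conditions: H5IO6, THF/Et2O, 0 °C
Reagents that add atoms: none
Why: Acid-promoted opening of the epoxide at its tertiary carbon and periodate glycol cleavage should give the aldehyde and acetone, so the aldehyde oxygen is the former epoxide oxygen; short contact at 0 °C spares the silyl ether.

Step 4
Reactants: 4 (4Z)-6-[(tert-butyldimethylsilyl)oxy]-4-methylhex-4-enal; 5 methyl acrylate
Product: 6 methyl (6Z)-8-[(tert-butyldimethylsilyl)oxy]-3-hydroxy-6-methyl-2-methylideneoct-6-enoate (racemic)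
Conditions: DABCO (1 equiv), 5 (3 equiv), MeOH, rt, several days
Reagents that add atoms: none
Why: Morita–Baylis–Hillman reaction of an unbranched aliphatic aldehyde, accelerated by the protic solvent; it installs C8, C9 and the carboxyl carbon, and the carbinol stereocentre at C7 is irrelevant.

Step 5
Reactants: 6 methyl (6Z)-8-[(tert-butyldimethylsilyl)oxy]-3-hydroxy-6-methyl-2-methylideneoct-6-enoate
Product: 7 methyl (6Z)-3-acetoxy-8-[(tert-butyldimethylsilyl)oxy]-6-methyl-2-methylideneoct-6-enoate (racemic)
Conditions: Ac2O, pyridine, DMAP (cat.), CH2Cl2, 0 °C to rt
Reagents that add atoms: acetic anhydride, CC(=O)OC(C)=O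
Why: Acylation of the secondary allylic alcohol gives the leaving group for the later addition–elimination.

Step 6
Reactants: 8 geraniol, (2E)-3,7-dimethylocta-2,6-dien-1-ol
Product: 9 geranyl bromide, (2E)-1-bromo-3,7-dimethylocta-2,6-diene
Conditions: PBr3 (0.4 equiv), Et2O, −10 °C
Reagents that add atoms: phosphorus tribromide, BrP(Br)Br
Why: Bromination of the primary allylic alcohol through its phosphite ester at low temperature keeps the E geometry and the primary position; the crude bromide is used directly.

Step 7
Reactants: 9 geranyl bromide
Product: 10 {[(2E)-3,7-dimethylocta-2,6-dien-1-yl]sulfonyl}benzene (geranyl phenyl sulfone)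
Conditions: PhSO2Na, DMF, rt
Reagents that add atoms: sodium benzenesulfinate, [Na+].[O-]S(=O)c1ccccc1
Why: S-alkylation of the ambident sulfinate by the soft primary allylic bromide (SN2) gives the sulfone with the E alkene unchanged.

Step 8
Reactants: 10 geranyl phenyl sulfone
Product: 11 2,2-dimethyl-3-[(3E)-3-methyl-5-(phenylsulfonyl)pent-3-en-1-yl]oxirane (racemic)
Conditions: mCPBA (1.05 equiv), CH2Cl2, 0 °C
Reagents that add atoms: 3-chloroperbenzoic acid, OOC(=O)c1cccc(Cl)c1
Why: Prilezhaev epoxidation; the alkene next to the electron-withdrawing sulfonylmethyl group is deactivated, so the terminal alkene reacts.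

Step 9
Reactants: 11 2,2-dimethyl-3-[(3E)-3-methyl-5-(phenylsulfonyl)pent-3-en-1-yl]oxirane
Product: 12 (4E)-4-methyl-6-(phenylsulfonyl)hex-4-enal
Conditions: H5IO6, THF/Et2O, 0 °C
Reagents that add atoms: none
Why: Epoxide opening and periodate cleavage as in step 3 give the C1 aldehyde and acetone.

Step 10
Reactants: 13 triethyl phosphonoacetate; 14 5-bromo-2-methylpent-2-ene
Product: 15 ethyl 2-(diethoxyphosphoryl)-6-methylhept-5-enoate (racemic)
Conditions: NaH, DMSO, rt; then 14, 50 °C
Reagents that add atoms: none
Why: C-alkylation (SN2) of the sodium phosphonoacetate by the primary bromide; a slight excess of 13 limits dialkylation.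

Step 11
Reactants: 12 (4E)-4-methyl-6-(phenylsulfonyl)hex-4-enal; 15 ethyl 2-(diethoxyphosphoryl)-6-methylhept-5-enoate
Product: 16 ethyl (2E,6E)-6-methyl-2-(4-methylpent-3-en-1-yl)-8-(phenylsulfonyl)octa-2,6-dienoate
Conditions: NaH, THF, 0 °C; then 12, 0 °C to rt
Reagents that add atoms: none
Why: Horner–Wadsworth–Emmons olefination forms C1=C15; reversible addition and elimination through the less crowded oxaphosphetane should place the ester trans to the C14 chain (E), and a minor Z isomer can be removed by chromatography. The phosphonate is kept in slight excess over NaH so that the allylic sulfone is not deprotonated.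

Step 12
Reactants: 16 ethyl (2E,6E)-6-methyl-2-(4-methylpent-3-en-1-yl)-8-(phenylsulfonyl)octa-2,6-dienoate
Product: 17 (2E,6E)-6-methyl-2-(4-methylpent-3-en-1-yl)-8-(phenylsulfonyl)octa-2,6-dien-1-ol
Conditions: DIBAL-H (2.5 equiv), CH2Cl2, −78 °C; aq. potassium sodium tartrate
Reagents that add atoms: none
Why: 1,2-Reduction of the conjugated ester by the electrophilic aluminium hydride gives the allylic alcohol (C16 oxygen); sulfone and alkenes are inert.

Step 13
Reactants: 17 (2E,6E)-6-methyl-2-(4-methylpent-3-en-1-yl)-8-(phenylsulfonyl)octa-2,6-dien-1-ol
Product: 18 {[(2E,6E)-7-(chloromethyl)-3,11-dimethyldodeca-2,6,10-trien-1-yl]sulfonyl}benzene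
Conditions: MsCl, LiCl, 2,4,6-collidine, DMF, 0 °C
Reagents that add atoms: lithium chloride, [Li+].[Cl-]; methanesulfonyl chloride, CS(=O)(=O)Cl (its chloride joins the same pool)
Why: In situ mesylation and SN2 displacement by chloride under buffered conditions convert the primary allylic alcohol to the chloride without allylic transposition or change of geometry.

Step 14
Reactants: 18 {[(2E,6E)-7-(chloromethyl)-3,11-dimethyldodeca-2,6,10-trien-1-yl]sulfonyl}benzene
Product: 20 trimethyl[(2E,6E)-6-methyl-2-(4-methylpent-3-en-1-yl)-8-(phenylsulfonyl)octa-2,6-dien-1-yl]silane, via allyltrichlorosilane 19 (not isolated)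
Conditions: HSiCl3, i-Pr2NEt, CuCl (5 mol%), Et2O, rt; filtration under argon; MeMgBr (excess), Et2O, 0 °C
Reagents that add atoms: trichlorosilane, Cl[SiH](Cl)Cl; methylmagnesium bromide, C[Mg]Br
Why: Copper-catalysed trichlorosilylation of a primary allylic chloride with HSiCl3 and an amine substitutes at the carbon that bore chlorine with retention of alkene geometry, and exhaustive methylation of the Si–Cl bonds gives the trimethylsilane. The copper salts are filtered off before the Grignard reagent is added and the methylation is run cold, so that the allylic sulfone is left alone.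

Step 15
Reactants: 20 trimethyl[(2E,6E)-6-methyl-2-(4-methylpent-3-en-1-yl)-8-(phenylsulfonyl)octa-2,6-dien-1-yl]silane; 7 methyl (6Z)-3-acetoxy-8-[(tert-butyldimethylsilyl)oxy]-6-methyl-2-methylideneoct-6-enoate
Product: 21 methyl (2E,5E,9E)-2-{(4Z)-6-[(tert-butyldimethylsilyl)oxy]-4-methylhex-4-en-1-ylidene}-6,14-dimethyl-4-(phenylsulfonyl)-10-[(trimethylsilyl)methyl]pentadeca-5,9,13-trienoate (racemic at C10)
Conditions: n-BuLi (1.05 equiv), THF, −78 °C; then 7, −78 to −40 °C
Reagents that add atoms: none
Why: The α-sulfonyl allyl anion reacts at its α-carbon C10 because the γ-carbon C12 is fully substituted; conjugate addition to the methylene C9 of the Morita–Baylis–Hillman acetate and loss of acetate (SN2′, addition–elimination) form C9–C10. The C7=C8 alkene should form with C6 trans to the ester, the geometry generally obtained from ester-derived acetates with carbon nucleophiles.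

Step 16
Reactants: 21 the C10 sulfone
Product: 22 methyl (2E,5E,9E)-2-{(4Z)-6-[(tert-butyldimethylsilyl)oxy]-4-methylhex-4-en-1-ylidene}-6,14-dimethyl-10-[(trimethylsilyl)methyl]pentadeca-5,9,13-trienoate
Conditions: Pd(PPh3)4 (5 mol%), NaBH4, THF/i-PrOH, 0 °C to rt
Reagents that add atoms: none
Why: Palladium-catalysed reductive desulfonylation: zerovalent palladium ionises the allylic sulfone to a π-allyl complex and borohydride delivers hydride to the less substituted terminus C10, which keeps C11=C12 in place and E. Under these conditions NaBH4 should leave the trisubstituted methyl enoate, the silyl ether and the allylsilane untouched.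

Step 17
Reactants: 22 the C2 silyl ether
Product: 23 methyl (2E,5E,9E)-2-[(4Z)-6-hydroxy-4-methylhex-4-en-1-ylidene]-6,14-dimethyl-10-[(trimethylsilyl)methyl]pentadeca-5,9,13-trienoate
Conditions: TBAF, AcOH (1:1), THF, 0 °C to rt
Reagents that add atoms: none
Why: Fluoride cleaves the primary allylic silyl ether; buffering with acetic acid and low temperature guard the allylic C–Si bond and the ester.

Step 18
Reactants: 23 the C2 alcohol
Product: 24 methyl (2E,5E,9E)-2-[(4Z)-6-chloro-4-methylhex-4-en-1-ylidene]-6,14-dimethyl-10-[(trimethylsilyl)methyl]pentadeca-5,9,13-trienoate (the Z allylic chloride at C2 with the C16 allylsilane)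
Conditions: MsCl, LiCl, 2,4,6-collidine, DMF, 0 °C
Reagents that add atoms: lithium chloride, [Li+].[Cl-]; methanesulfonyl chloride, CS(=O)(=O)Cl (its chloride joins the same pool)
Why: Mesylate/chloride exchange as in step 13; the non-acidic conditions leave the acid-sensitive allylsilane intact and the SN2 course keeps the Z geometry and the primary position of chlorine. The chloride is used at once.

Step 19
Reactants: 24 the Z allylic chloride with the C16 allylsilane
Product: 25 methyl (1E,5Z,8R,11E)-5,11-dimethyl-8-(6-methylhepta-1,5-dien-2-yl)cyclotetradeca-1,5,11-triene-1-carboxylate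
Conditions: 1-[3,5-bis(trifluoromethyl)phenyl]-3-{3,3-dimethyl-1-oxo-1-[2-(pyren-4-yl)pyrrolidin-1-yl]butan-2-yl}thiourea (20 mol%; the unlike diastereomer, as the antipode that gives 25), 4 Å MS, t-BuOMe, 0.002 M, −30 °C
Reagents that add atoms: none
Why: Proposed new method: the two N–H bonds of the thiourea bind and pull chloride from C2, giving a contact ion pair of the Z-configured allyl cation (C2–C3–C4) with catalyst-bound chloride; C1 of the allylsilane attacks C2, the charge developing at C15 is stabilised by the β-silicon, and the bound chloride removes Me3Si from C16, which fixes the C15=C16 methylene, releases Me3SiCl and frees the catalyst. The closest known reaction types are enantioselective cation–olefin and tail-to-head terpene cyclisations of allylic chlorides under chiral urea or thiourea anion-binding catalysis, and Lewis acid-promoted allylsilane alkylations (Hosomi–Sakurai type); none has closed a 14-membered ring with control of a stereocentre. The ring closes in a 14-exo-trig mode with respect to C1=C15, C15 and C16 staying outside the ring; high dilution suppresses bimolecular allylation, and the cis ring junctions at C3=C4 and C7=C8 bend the chain towards the reacting ends. The only new stereocentre, C1, is set by the chiral ion pair: the pyrenyl group is expected to cover one face of the allyl cation through a cation–π contact so that the allylsilane approaches from the open face, and which catalyst enantiomer gives R has to be found by experiment. Chemoselectivity comes from the substrate: the C7=C8 alkene, which in a simple neryl cation would close a six-membered ring, is switched off by its ester, and the allylsilane is several orders of magnitude more nucleophilic than the C11=C12 and prenyl alkenes. Attack at C2 and not C4 follows from the unhindered primary terminus, and attack through C1 and not C15 from the β-silicon effect. The Z geometry of C3=C4 should survive because rotation of the allyl cation is slow at −30 °C compared with capture.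

Step 20
Reactants: 25 the macrocyclic methyl ester
Product: 26 (1E,5Z,8R,11E)-5,11-dimethyl-8-(6-methylhepta-1,5-dien-2-yl)cyclotetradeca-1,5,11-triene-1-carboxylic acid (CNP0168903.1)
Conditions: LiOH, THF/MeOH/H2O, 40 °C; then 1 M HCl, 0 °C, to pH 4
Reagents that add atoms: lithium hydroxide, [Li+].[OH-]
Why: Saponification of the conjugated methyl ester; C1 has no acidifying neighbour and the skipped alkenes do not migrate under hydroxide at 40 °C, and cold, mild acidification avoids acid-promoted isomerisation.

## Compound list

1 | nerol, (2Z)-3,7-dimethylocta-2,6-dien-1-ol | CC(C)=CCC/C(C)=C\CO | starting material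
2 | tert-butyl{[(2Z)-3,7-dimethylocta-2,6-dien-1-yl]oxy}dimethylsilane | CC(C)=CCC/C(C)=C\CO[Si](C)(C)C(C)(C)C | intermediate
3 | tert-butyl{[(2Z)-5-(3,3-dimethyloxiran-2-yl)-3-methylpent-2-en-1-yl]oxy}dimethylsilane (racemic) | CC1(C)OC1CC/C(C)=C\CO[Si](C)(C)C(C)(C)C | intermediate
4 | (4Z)-6-[(tert-butyldimethylsilyl)oxy]-4-methylhex-4-enal | O=CCC/C(C)=C\CO[Si](C)(C)C(C)(C)C | intermediate
5 | methyl acrylate | C=CC(=O)OC | starting material
6 | methyl (6Z)-8-[(tert-butyldimethylsilyl)oxy]-3-hydroxy-6-methyl-2-methylideneoct-6-enoate (racemic) | C=C(C(=O)OC)C(O)CC/C(C)=C\CO[Si](C)(C)C(C)(C)C | intermediate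
7 | methyl (6Z)-3-acetoxy-8-[(tert-butyldimethylsilyl)oxy]-6-methyl-2-methylideneoct-6-enoate (racemic) | C=C(C(=O)OC)C(OC(C)=O)CC/C(C)=C\CO[Si](C)(C)C(C)(C)C | intermediate
8 | geraniol, (2E)-3,7-dimethylocta-2,6-dien-1-ol | CC(C)=CCC/C(C)=C/CO | starting material
9 | geranyl bromide, (2E)-1-bromo-3,7-dimethylocta-2,6-diene | CC(C)=CCC/C(C)=C/CBr | intermediate
10 | {[(2E)-3,7-dimethylocta-2,6-dien-1-yl]sulfonyl}benzene | CC(C)=CCC/C(C)=C/CS(=O)(=O)c1ccccc1 | intermediate
11 | 2,2-dimethyl-3-[(3E)-3-methyl-5-(phenylsulfonyl)pent-3-en-1-yl]oxirane (racemic) | CC1(C)OC1CC/C(C)=C/CS(=O)(=O)c1ccccc1 | intermediate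
12 | (4E)-4-methyl-6-(phenylsulfonyl)hex-4-enal | O=CCC/C(C)=C/CS(=O)(=O)c1ccccc1 | intermediate
13 | triethyl phosphonoacetate | CCOC(=O)CP(=O)(OCC)OCC | starting material
14 | 5-bromo-2-methylpent-2-ene | CC(C)=CCCBr | starting material
15 | ethyl 2-(diethoxyphosphoryl)-6-methylhept-5-enoate (racemic) | CCOC(=O)C(CCC=C(C)C)P(=O)(OCC)OCC | intermediate
16 | ethyl (2E,6E)-6-methyl-2-(4-methylpent-3-en-1-yl)-8-(phenylsulfonyl)octa-2,6-dienoate | CCOC(=O)/C(CCC=C(C)C)=C/CC/C(C)=C/CS(=O)(=O)c1ccccc1 | intermediate
17 | (2E,6E)-6-methyl-2-(4-methylpent-3-en-1-yl)-8-(phenylsulfonyl)octa-2,6-dien-1-ol | OC/C(CCC=C(C)C)=C/CC/C(C)=C/CS(=O)(=O)c1ccccc1 | intermediate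
18 | {[(2E,6E)-7-(chloromethyl)-3,11-dimethyldodeca-2,6,10-trien-1-yl]sulfonyl}benzene | ClC/C(CCC=C(C)C)=C/CC/C(C)=C/CS(=O)(=O)c1ccccc1 | intermediate
19 | trichloro[(2E,6E)-6-methyl-2-(4-methylpent-3-en-1-yl)-8-(phenylsulfonyl)octa-2,6-dien-1-yl]silane (not isolated) | Cl[Si](Cl)(Cl)C/C(CCC=C(C)C)=C/CC/C(C)=C/CS(=O)(=O)c1ccccc1 | intermediate
20 | trimethyl[(2E,6E)-6-methyl-2-(4-methylpent-3-en-1-yl)-8-(phenylsulfonyl)octa-2,6-dien-1-yl]silane | C[Si](C)(C)C/C(CCC=C(C)C)=C/CC/C(C)=C/CS(=O)(=O)c1ccccc1 | intermediate
21 | methyl (2E,5E,9E)-2-{(4Z)-6-[(tert-butyldimethylsilyl)oxy]-4-methylhex-4-en-1-ylidene}-6,14-dimethyl-4-(phenylsulfonyl)-10-[(trimethylsilyl)methyl]pentadeca-5,9,13-trienoate (racemic at C10) | CC(C)(C)[Si](C)(C)OC/C=C(/C)CC/C=C(/C(=O)OC)CC(S(=O)(=O)c1ccccc1)/C=C(\C)CC/C=C(/C[Si](C)(C)C)CCC=C(C)C | intermediate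
22 | methyl (2E,5E,9E)-2-{(4Z)-6-[(tert-butyldimethylsilyl)oxy]-4-methylhex-4-en-1-ylidene}-6,14-dimethyl-10-[(trimethylsilyl)methyl]pentadeca-5,9,13-trienoate | CC(C)(C)[Si](C)(C)OC/C=C(/C)CC/C=C(/C(=O)OC)CC/C=C(\C)CC/C=C(/C[Si](C)(C)C)CCC=C(C)C | intermediate
23 | methyl (2E,5E,9E)-2-[(4Z)-6-hydroxy-4-methylhex-4-en-1-ylidene]-6,14-dimethyl-10-[(trimethylsilyl)methyl]pentadeca-5,9,13-trienoate | OC/C=C(/C)CC/C=C(/C(=O)OC)CC/C=C(\C)CC/C=C(/C[Si](C)(C)C)CCC=C(C)C | intermediate
24 | methyl (2E,5E,9E)-2-[(4Z)-6-chloro-4-methylhex-4-en-1-ylidene]-6,14-dimethyl-10-[(trimethylsilyl)methyl]pentadeca-5,9,13-trienoate | ClC/C=C(/C)CC/C=C(/C(=O)OC)CC/C=C(\C)CC/C=C(/C[Si](C)(C)C)CCC=C(C)C | intermediate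
25 | methyl (1E,5Z,8R,11E)-5,11-dimethyl-8-(6-methylhepta-1,5-dien-2-yl)cyclotetradeca-1,5,11-triene-1-carboxylate | C=C(CCC=C(C)C)[C@H]1C/C=C(/C)CC/C=C(/C(=O)OC)CC/C=C(\C)CC1 | intermediate
26 | (1E,5Z,8R,11E)-5,11-dimethyl-8-(6-methylhepta-1,5-dien-2-yl)cyclotetradeca-1,5,11-triene-1-carboxylic acid | C=C(CCC=C(C)C)[C@H]1C/C=C(/C)CC/C=C(/C(=O)O)CC/C=C(\C)CC1 | target

## Step count and least certain steps

Total step count: 20. Longest linear sequence: 14 steps (8 to 26 through steps 6–9 and 11–20).

**Step 19 (key step, proposed new method).**
- What may go wrong: a neutral hydrogen-bond donor may ionise the primary allylic chloride too slowly, so that nothing happens or only an unselective background path runs. Face selection may be poor in a large, flexible transition state. The allyl cation may lose a proton, collapse to the tertiary chloride at C4, or react between two molecules.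
- Fallback (known chemistry): it sets out from 24. Cyclisation without asymmetric induction under a conventional Lewis acid (ZnCl2·OEt2 cat., CH2Cl2, −78 °C, high dilution; the known Lewis acid-catalysed coupling of allylic chlorides with allylsilanes) should give the racemic macrocyclic methyl ester F1. Its enantiomers are separated by preparative HPLC on a chiral stationary phase, and the R enantiomer is 25, where the route is rejoined. Asymmetric catalysis is replaced by resolution, at the cost of half the material.

**Step 16.**
- What may go wrong: hydride delivery to the wrong allyl terminus, loss of the E geometry through π-allyl isomerisation, β-hydride elimination to a diene, or slow ionisation of the sulfone with the mild hydride source.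
- Fallback: it sets out from 21. Saponification (LiOH) gives the sulfone carboxylic acid F2. Its lithium carboxylate, which resists hydride, is desulfonylated with LiBHEt3 and PdCl2(dppp) in THF at 0 °C to the desulfonylated carboxylic acid F3. Re-esterification with trimethylsilyldiazomethane in MeOH/toluene returns to the route at 22.

**Step 15.**
- What may go wrong: 1,2-addition of the lithiated sulfone to an ester carbonyl, proton transfer to the acetate, or incomplete E selectivity in the elimination.
- Fallback: it sets out from 6 (and 20). NBS/Me2S in CH2Cl2 converts 6 with allylic transposition into methyl (2Z,6Z)-2-(bromomethyl)-8-[(tert-butyldimethylsilyl)oxy]-6-methylocta-2,6-dienoate F4, whose geometry is fixed and purified before the union. Direct SN2 alkylation of lithiated 20 with F4 (THF, −78 °C) returns to the route at 21.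

**Step 14.**
- What may go wrong: copper-promoted substitution of the allylic sulfone by the Grignard reagent, or deprotonation and C-silylation of the sulfone during methylation.
- Fallback: it sets out from 17 and avoids chloride 18 and all organomagnesium chemistry. Direct palladium-catalysed silylation of the allylic alcohol with hexamethyldisilane (Pd(BF4)2(MeCN)4 cat., DMSO/MeOH, 50 °C) puts silicon on the less hindered terminus C16 and returns at 20. No new compound is made (F0). The trade-off is possible partial loss of the C1=C15 geometry through the π-allyl intermediate.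

**Step 11.**
- What may go wrong: incomplete E selectivity of the olefination with an α-branched phosphonate, giving an isomer mixture that is hard to separate.
- Fallback: it sets out from 14 and 12. Alkylation of ethyl (triphenylphosphoranylidene)acetate with 14 (EtOAc, reflux), then aqueous NaOH, gives the stabilised ylide ethyl 6-methyl-2-(triphenylphosphoranylidene)hept-5-enoate F5. Its base-free Wittig reaction with 12 (toluene, 80 °C), which is reliably E-selective for α-substituted stabilised ylides, returns to the route at 16.

## Further compounds

F1 | step 19 | racemic macrocyclic methyl ester | C=C(CCC=C(C)C)C1C/C=C(/C)CC/C=C(/C(=O)OC)CC/C=C(\C)CC1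
F2 | step 16 | sulfone carboxylic acid (acid of 21) | CC(C)(C)[Si](C)(C)OC/C=C(/C)CC/C=C(/C(=O)O)CC(S(=O)(=O)c1ccccc1)/C=C(\C)CC/C=C(/C[Si](C)(C)C)CCC=C(C)C
F3 | step 16 | desulfonylated carboxylic acid (acid of 22) | CC(C)(C)[Si](C)(C)OC/C=C(/C)CC/C=C(/C(=O)O)CC/C=C(\C)CC/C=C(/C[Si](C)(C)C)CCC=C(C)C
F4 | step 15 | methyl (2Z,6Z)-2-(bromomethyl)-8-[(tert-butyldimethylsilyl)oxy]-6-methylocta-2,6-dienoate | COC(=O)/C(CBr)=C/CC/C(C)=C\CO[Si](C)(C)C(C)(C)C
F0 | step 14 | none | none
F5 | step 11 | ethyl 6-methyl-2-(triphenylphosphoranylidene)hept-5-enoate | CCOC(=O)C(CCC=C(C)C)=P(c1ccccc1)(c1ccccc1)c1ccccc1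
A1 | alternative 1 | 14-membered carbocycle with a carboxyl on C14 and a silyloxymethyl group on C8 | C=C(CCC=C(C)C)[C@H]1C/C=C(/C)CC/C=C(/CO[Si](C)(C)C(C)(C)C)CC/C=C(\C)CC1C(=O)O
A2 | alternative 1 | 14-membered lactone with ring oxygen and isopropenyl group on C11 and acyl carbon on C14 | O=C1C[C@@H](C(=C)CCC=C(C)C)C/C=C(/C)CC/C=C(/CO[Si](C)(C)C(C)(C)C)CCC(C(C)=C)O1
A3 | alternative 2 | macrocycle with a silyloxymethyl group on C8 | C=C(CCC=C(C)C)[C@H]1C/C=C(/C)CC/C=C(/CO[Si](C)(C)C(C)(C)C)CC/C=C(\C)CC1
A4 | alternative 2 | linear Z alkenyl iodide (C4) with N-acyloxyphthalimide on C5 | I/C(C)=C\C[C@H](C(=C)CCC=C(C)C)CC/C(C)=C/CC/C(CO[Si](C)(C)C(C)(C)C)=C\CCC(=O)ON1C(=O)c2ccccc2C1=O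
A5 | alternative 3 | anti C14 homoallylic alcohol macrocycle | C=C(CCC=C(C)C)[C@H]1C/C=C(/C)CC/C=C(/C(=O)OC)CC/C=C(\C)C[C@@H]1O
A6 | alternative 3 | linear C14 aldehyde with C16 allylic bromide | O=CC/C(C)=C/CC/C(C(=O)OC)=C\CC/C(C)=C\CC=C(CBr)CCC=C(C)C
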